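**Retrosynthetic overview**
- The strategy rests on ring A, a benzene substituted on all six carbons. The run C5–C6–C7–C8, each carbon bearing oxygen (OH, OMe, OMe, OMe), is taken from the four-membered ring of dimethyl squarate. The fusion carbons C4a and C8a are C5 and C6 of a monocyclic 4-pyranone that is ring C and already carries ring B at C2 and the protected 3-oxygen.
- Disconnections, backwards: O-debenzylation; ring A by C4a–C5 bond formation in a 4π-opening/6π-closure cascade of a 4-methoxy-4-(pyranon-6-yl)cyclobutenone; the C8–C8a bond by addition of the C6-lithiated pyranone to the squarate; the C2–C1' bond by Suzuki coupling of a 2-bromopyranone.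
- Ring order: ring C is bought (pyromeconic acid), ring B is attached by cross-coupling, ring A is closed last.

Key step: step 6

Assumption: the target is achiral, so the two cyclobutenone intermediates are carried as racemates; pyromeconic acid, 4-benzyloxyphenylboronic acid and dimethyl squarate are taken as purchased.

**Step 1**
Reactants: 1 pyromeconic acid (3-hydroxy-4H-pyran-4-one)
Product: 2 2-bromo-3-hydroxy-4H-pyran-4-one
Conditions: NBS, MeCN, 0 °C to rt
Reagents that add atoms: N-bromosuccinimide, O=C1CCC(=O)N1Br
Why: Electrophilic bromination of the enolic hydroxypyranone should occur at C2, the terminus of the C2=C3 enol next to the hydroxyl, as in the C-halogenation of kojic-acid-type hydroxypyranones; no stereocenter is formed.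

**Step 2**
Reactants: 2 2-bromo-3-hydroxy-4H-pyran-4-one
Product: 3 3-benzyloxy-2-bromo-4H-pyran-4-one
Conditions: BnBr, K2CO3, DMF, rt
Reagents that add atoms: benzyl bromide, BrCc1ccccc1
Why: Williamson O-alkylation of the acidic enolic hydroxyl gives an ether that should survive cross-coupling, lithium amide base and heat and that is removed by hydrogenolysis at the end.

**Step 3**
Reactants: 3 3-benzyloxy-2-bromo-4H-pyran-4-one; 4 4-benzyloxyphenylboronic acid
Product: 5 3-benzyloxy-2-(4-benzyloxyphenyl)-4H-pyran-4-one
Conditions: Pd(PPh3)4 (cat.), K2CO3, 1,4-dioxane/H2O, 80 °C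
Reagents that add atoms: none
Why: Suzuki–Miyaura coupling: the C2–Br bond of the vinylogous acyl bromide should add readily to zerovalent palladium, and transmetalation and reductive elimination join ring B to C2, the carbonate base being mild enough to leave the pyranone ring closed.

**Step 4**
Reactants: 5 3-benzyloxy-2-(4-benzyloxyphenyl)-4H-pyran-4-one; 6 dimethyl squarate (3,4-dimethoxycyclobut-3-ene-1,2-dione)
Product: 9 racemic 3-benzyloxy-2-(4-benzyloxyphenyl)-6-(1-hydroxy-2,3-dimethoxy-4-oxocyclobut-2-en-1-yl)-4H-pyran-4-one, via 6-lithiopyranone 7 (not isolated), via lithium cyclobutenolate 8 (not isolated)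
Conditions: lithium 2,2,6,6-tetramethylpiperidide (from the amine and n-BuLi), THF, −78 °C, 5 added to the base; then cannulated onto 6 in THF, −78 °C; aq. NH4Cl, −78 °C
Reagents that add atoms: none
Why: Proposed new method: C6–H is the only vinylic hydrogen next to the ring oxygen (C2 is blocked by the aryl group), so the hindered, non-nucleophilic amide should remove it under kinetic control in the way the same base lithiates chromones at C2 and alkyllithiums lithiate dihydropyrans next to oxygen (closest known reaction type: vinylic lithiation alpha to a ring oxygen), and the vinyllithium should then add 1,2 to one of the two equivalent squarate carbonyls as aryl- and alkenyllithiums do, the new quaternary carbinol carbon arising as a racemate because the two faces of the squarate are equivalent.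

**Step 5**
Reactants: 9 racemic 3-benzyloxy-2-(4-benzyloxyphenyl)-6-(1-hydroxy-2,3-dimethoxy-4-oxocyclobut-2-en-1-yl)-4H-pyran-4-one
Product: 10 racemic 3-benzyloxy-2-(4-benzyloxyphenyl)-6-(1,2,3-trimethoxy-4-oxocyclobut-2-en-1-yl)-4H-pyran-4-one
Conditions: MeI, Ag2O, MeCN, rt, dark
Reagents that add atoms: iodomethane, CI
Why: Silver-oxide-mediated O-methylation (Purdie methylation) alkylates the tertiary cyclobutenol under nearly neutral conditions, which should avoid both ring opening of a free alkoxide and the methylation at the pyranone carbonyl oxygen expected with methyl triflate; the stereocenter is untouched and stays racemic.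

**Step 6**
Reactants: 10 racemic 3-benzyloxy-2-(4-benzyloxyphenyl)-6-(1,2,3-trimethoxy-4-oxocyclobut-2-en-1-yl)-4H-pyran-4-one
Product: 13 3,4'-bis(benzyloxy)-5-hydroxy-6,7,8-trimethoxyflavone, via dienylketene 11 (not isolated), via cyclohexadienone 12 (not isolated)
Conditions: PhMe (degassed, 0.02 M), 110 °C, Ar
Reagents that add atoms: none
Why: Proposed new method: Heating should break the cyclobutenone C1–C4 bond in a conrotatory 4π electrocyclic opening to dienylketene 11, in which the C4 methoxy donor turns outward and the pyranonyl group inward, next to the ketene. The ketene carbon then bonds to pyranone C5 in a thermal disrotatory 6π electrocyclization, which closes ring A as a six-membered carbocycle through the new C4a–C5 bond and gives dienone 12; enolization of its doubly activated C4a–H gives phenol 13. The closest known reaction is the Moore rearrangement of 4-aryl-, 4-heteroaryl- and 4-alkenyl-4-alkoxycyclobutenones to mono-protected hydroquinones; the extension is the use of the C5=C6 bond of a 4-pyranone as the 2π partner, which should be favourable because C5 is the nucleophilic carbon of this vinylogous ester and little aromatic stabilization is given up. No stereocenter remains, since the quaternary carbon of 10 becomes aromatic C8 and the transient sp3 C4a of 12 is lost on tautomerization. The step needs inward rotation of the pyranonyl group, secured by the outward preference of the 4-methoxy group, and a single orientation of ring fusion, secured because C5 is the only carbon next to the point of attachment that can accept the ketene (the other neighbour of C6 is the ring oxygen); the 5-OH/8-OMe pattern follows from which squarate carbon carries the ketene oxygen.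

**Step 7**
Reactants: 13 3,4'-bis(benzyloxy)-5-hydroxy-6,7,8-trimethoxyflavone
Product: 14 3,5,4'-trihydroxy-6,7,8-trimethoxyflavone
Conditions: H2 (1 atm), 10% Pd/C, EtOAc/MeOH, rt
Reagents that add atoms: none
Why: Catalytic hydrogenolysis cleaves both benzylic C–O bonds (O3 and O4'), while the methyl ethers, the chelated 5-OH and the C2=C3 bond of the conjugated flavonol should be left alone; no stereocenter is involved.

**Compound list**
1 | pyromeconic acid (3-hydroxy-4H-pyran-4-one) | O=c1ccocc1O | starting material
2 | 2-bromo-3-hydroxy-4H-pyran-4-one | O=c1ccoc(Br)c1O | intermediate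
3 | 3-benzyloxy-2-bromo-4H-pyran-4-one | O=c1ccoc(Br)c1OCc1ccccc1 | intermediate
4 | 4-benzyloxyphenylboronic acid | OB(O)c1ccc(OCc2ccccc2)cc1 | starting material
5 | 3-benzyloxy-2-(4-benzyloxyphenyl)-4H-pyran-4-one | O=c1ccoc(-c2ccc(OCc3ccccc3)cc2)c1OCc1ccccc1 | intermediate
6 | dimethyl squarate (3,4-dimethoxycyclobut-3-ene-1,2-dione) | COC1=C(OC)C(=O)C1=O | starting material
7 | 3-benzyloxy-2-(4-benzyloxyphenyl)-6-lithio-4H-pyran-4-one | [Li]c1cc(=O)c(OCc2ccccc2)c(-c2ccc(OCc3ccccc3)cc2)o1 | intermediate
8 | lithium alkoxide of 9 (racemic) | COC1=C(OC)C(O[Li])(c2cc(=O)c(OCc3ccccc3)c(-c3ccc(OCc4ccccc4)cc3)o2)C1=O | intermediate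
9 | 3-benzyloxy-2-(4-benzyloxyphenyl)-6-(1-hydroxy-2,3-dimethoxy-4-oxocyclobut-2-en-1-yl)-4H-pyran-4-one (racemic) | COC1=C(OC)C(O)(c2cc(=O)c(OCc3ccccc3)c(-c3ccc(OCc4ccccc4)cc3)o2)C1=O | intermediate
10 | 3-benzyloxy-2-(4-benzyloxyphenyl)-6-(1,2,3-trimethoxy-4-oxocyclobut-2-en-1-yl)-4H-pyran-4-one (racemic) | COC1=C(OC)C(OC)(c2cc(=O)c(OCc3ccccc3)c(-c3ccc(OCc4ccccc4)cc3)o2)C1=O | intermediate
11 | (3Z)-4-[5-benzyloxy-6-(4-benzyloxyphenyl)-4-oxo-4H-pyran-2-yl]-2,3,4-trimethoxybuta-1,3-dien-1-one (dienylketene, pyranonyl cis to the ketene-bearing carbon) | O=C=C(OC)/C(OC)=C(/OC)c1cc(=O)c(OCc2ccccc2)c(-c2ccc(OCc3ccccc3)cc2)o1 | intermediate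
12 | 3-benzyloxy-2-(4-benzyloxyphenyl)-6,7,8-trimethoxy-4aH-chromene-4,5-dione (racemic 4a-H dienone tautomer of 13) | COC1=C(OC)C(=O)C2C(=O)C(OCc3ccccc3)=C(c3ccc(OCc4ccccc4)cc3)OC2=C1OC | intermediate
13 | 3,4'-bis(benzyloxy)-5-hydroxy-6,7,8-trimethoxyflavone | COc1c(OC)c(O)c2c(=O)c(OCc3ccccc3)c(-c3ccc(OCc4ccccc4)cc3)oc2c1OC | intermediate
14 | 3,5,4'-trihydroxy-6,7,8-trimethoxyflavone | COc1c(OC)c(O)c2c(=O)c(O)c(-c3ccc(O)cc3)oc2c1OC | target

**Step count**
Total step count: 7. Longest linear sequence: 7 steps (1 to 14); 4 and 6 enter as purchased partners.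

**Steps most likely to fail**

Step 4 (Proposed new method). The deprotonation at C6 may be outrun by addition of the amide, or of the first-formed vinyllithium, to pyranone that is not yet metalated (self-condensation). Removal of a benzylic proton of the O3 benzyl ether may also compete, so that no clean C6 nucleophile reaches the squarate.

Fallback, known chemistry, setting out from 6 and coming back at 14: the pyranone is given up as the nucleophile and ring A is made first with a precedented alkenyllithium.
- 1-Methoxyvinyllithium (methyl vinyl ether, t-BuLi, THF) adds to 6 to give racemic 4-hydroxy-2,3-dimethoxy-4-(1-methoxyvinyl)cyclobut-2-en-1-one F1.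
- MeI/Ag2O gives racemic 2,3,4-trimethoxy-4-(1-methoxyvinyl)cyclobut-2-en-1-one F2.
- Thermolysis in toluene, the established ring expansion of 4-alkenyl-4-alkoxycyclobutenones, gives 2,3,4,5-tetramethoxyphenol F3.
- Friedel–Crafts acetylation at the only free ring position (BF3·OEt2, AcOH) gives 1-(2-hydroxy-3,4,5,6-tetramethoxyphenyl)ethanone F4.
- Claisen–Schmidt condensation with 4-benzyloxybenzaldehyde (KOH, EtOH) gives (E)-3-(4-benzyloxyphenyl)-1-(2-hydroxy-3,4,5,6-tetramethoxyphenyl)prop-2-en-1-one F5.
- Oxidative cyclization with I2 in DMSO gives 4'-benzyloxy-5,6,7,8-tetramethoxyflavone F6.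
- Epoxidation of the C2=C3 bond with dimethyldioxirane and acid-induced opening gives 4'-benzyloxy-3-hydroxy-5,6,7,8-tetramethoxyflavone F7.
- BCl3 in CH2Cl2 cleaves the 5-methyl ether, activated by chelation to the C4 carbonyl, together with the benzyl ether and gives 14.

Step 6 (Proposed new method). The dienylketene may not close onto the pyranone C5=C6 bond fast enough. It would then be lost to dimerization or to capture by adventitious nucleophiles, or the substrate may decompose on prolonged heating.

Fallback, known chemistry, setting out from 6 (with 4 as the ring B donor) and coming back at 14: the ring expansion is run on the precedented 1-methoxyvinyl adduct, and the heterocycle is annulated afterwards.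
- 6 is taken through F1, F2 and F3 to acetophenone F4 as described for step 4.
- DMF dimethyl acetal converts F4 into (E)-3-(dimethylamino)-1-(2-hydroxy-3,4,5,6-tetramethoxyphenyl)prop-2-en-1-one F8.
- Acid (HCl, CH2Cl2) closes ring C to 5,6,7,8-tetramethoxy-4H-chromen-4-one F9.
- Conjugate addition of boronic acid 4 catalysed by Pd(OCOCF3)2 and 2,2'-bipyridine gives racemic 2-(4-benzyloxyphenyl)-5,6,7,8-tetramethoxychroman-4-one F10.
- Dehydrogenation with I2 in DMSO gives flavone F6, which is carried through F7 to 14 as above.

Step 5. Alkylation at the hindered tertiary hydroxyl may be slow. The pyranone carbonyl oxygen could then be methylated in competition, or the cyclobutenol could fragment during long exposure to the basic silver salt.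

Fallback, setting out from 9 and coming back at 13: the methylation is moved behind the ring expansion.
- Thermolysis of 9 itself in degassed toluene should give, by the same cascade with the hydroxyl group turning outward, the hydroquinone 3,4'-bis(benzyloxy)-5,8-dihydroxy-6,7-dimethoxyflavone F11.
- Its 5-OH is held in a hydrogen bond to the C4 carbonyl, so one equivalent of Me2SO4 with K2CO3 in acetone under argon should methylate only the 8-OH and give 13.

**Further compounds**
F1 | step 4 | 4-hydroxy-2,3-dimethoxy-4-(1-methoxyvinyl)cyclobut-2-en-1-one (racemic) | COC(=C)C1(O)C(OC)=C(OC)C1=O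
F2 | step 4 | 2,3,4-trimethoxy-4-(1-methoxyvinyl)cyclobut-2-en-1-one (racemic) | COC(=C)C1(OC)C(OC)=C(OC)C1=O
F3 | step 4 | 2,3,4,5-tetramethoxyphenol | COc1cc(O)c(OC)c(OC)c1OC
F4 | step 4 | 1-(2-hydroxy-3,4,5,6-tetramethoxyphenyl)ethanone | CC(=O)c1c(O)c(OC)c(OC)c(OC)c1OC
F5 | step 4 | (E)-3-(4-benzyloxyphenyl)-1-(2-hydroxy-3,4,5,6-tetramethoxyphenyl)prop-2-en-1-one | O=C(/C=C/c1ccc(OCc2ccccc2)cc1)c1c(O)c(OC)c(OC)c(OC)c1OC
F6 | step 4 | 4'-benzyloxy-5,6,7,8-tetramethoxyflavone | COc1c(OC)c(OC)c2oc(-c3ccc(OCc4ccccc4)cc3)cc(=O)c2c1OC
F7 | step 4 | 4'-benzyloxy-3-hydroxy-5,6,7,8-tetramethoxyflavone | COc1c(OC)c(OC)c2oc(-c3ccc(OCc4ccccc4)cc3)c(O)c(=O)c2c1OC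
F8 | step 6 | (E)-3-(dimethylamino)-1-(2-hydroxy-3,4,5,6-tetramethoxyphenyl)prop-2-en-1-one | CN(C)/C=C/C(=O)c1c(O)c(OC)c(OC)c(OC)c1OC
F9 | step 6 | 5,6,7,8-tetramethoxy-4H-chromen-4-one | COc1c(OC)c(OC)c2occc(=O)c2c1OC
F10 | step 6 | 2-(4-benzyloxyphenyl)-5,6,7,8-tetramethoxychroman-4-one (racemic) | COc1c(OC)c(OC)c2OC(c3ccc(OCc4ccccc4)cc3)CC(=O)c2c1OC
F11 | step 5 | 3,4'-bis(benzyloxy)-5,8-dihydroxy-6,7-dimethoxyflavone | COc1c(OC)c(O)c2c(=O)c(OCc3ccccc3)c(-c3ccc(OCc4ccccc4)cc3)oc2c1O
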